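**Strategy.** Numbering used throughout: C1 = quaternary epoxide carbon (bears CH2OBz), C2 = CHOBz, C3 = CHOH, C4=C5, C6 = epoxide CH. The cyclohexene ring is cut at C2–C3 and C1–C6. Its C3(O)–C4=C5–C6(O) unit is furan in disguise, and C1–C2 with the exocyclic carbon is 2-bromoacrolein; these two achiral liquids are the precursors. One enantioselective Diels–Alder reaction makes both bonds and fixes C3. Loss of HBr, exo addition of benzoate and ejection of the oxygen bridge from C6 then give a cis hydroxy benzoate diene, so the furan oxygen ends as the C3 hydroxyl. Sharpless epoxidation of C1=C6 and benzoylation complete the target.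

Key step: step 1

Assumption: the oxazaborolidinone from N-tosyl-(S)-tryptophan is taken to give the (2R)-bromo aldehydes in the parent 2-bromoacrolein reactions, so its mirror image from the (R)-amino acid is used to reach 3.

Step 1
Reactants: 1 furan; 2 2-bromoprop-2-enal
Product: 3 (1S,2S,4S)-2-bromo-7-oxabicyclo[2.2.1]hept-5-ene-2-carbaldehyde
Conditions: (4R)-2-butyl-4-(1H-indol-3-ylmethyl)-3-(4-methylbenzenesulfonyl)-1,3,2-oxazaborolidin-5-one (10 mol%, made in situ from N-tosyl-(R)-tryptophan and BuB(OH)2), furan (5 equiv), CH2Cl2, −78 °C; used cold and at once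
Reagents that add atoms: none
Why: Concerted suprafacial [4+2] cycloaddition (Diels–Alder reaction) of furan with 2-bromoacrolein held s-cis on the boron Lewis acid; the closest known type is the oxazaborolidinone-catalysed Diels–Alder reaction of 2-haloacroleins with furan and cyclopentadiene. The cyclohexene ring C1–C6 is closed by intermolecular cycloaddition across the furan 2,5-positions, which leaves the furan oxygen as a one-atom bridge between C3 and C6. The bridgehead C3, kept to the end, and the transient centres C6 and C1 are set by the catalyst, whose indole ring covers one face of the bound aldehyde so that furan adds to the open face. Exo placement of the formyl group (bromine endo) is secured by the α-bromine, and face plus exo selectivity together decide which enantiomer of dienal 4 forms in step 2. The low temperature is needed to stop cycloreversion of the adduct, which would erode both selectivities.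

Step 2
Reactants: 3 (1S,2S,4S)-2-bromo-7-oxabicyclo[2.2.1]hept-5-ene-2-carbaldehyde
Product: 5 (1S,6R)-2-formyl-6-hydroxycyclohexa-2,4-dien-1-yl benzoate, via oxanorbornadiene aldehyde 4 (not isolated)
Conditions: DBU (1.0 equiv), CH2Cl2, −40 to 0 °C; then PhCO2H (3 equiv), Et3N (0.3 equiv), 0 °C to rt
Reagents that add atoms: benzoic acid, O=C(O)c1ccccc1
Why: Proposed new method: DBU removes HBr by syn-periplanar E2 toward the only non-bridgehead β-carbon (dehydrobromination of an α-bromo aldehyde), giving the strained enal 4; benzoate then adds to its β-carbon from the exo face (the face of the oxygen bridge) and the enolate expels the bridge oxygen from the adjacent bridgehead C6 (E1cB, made irreversible by strain release while the carboxylate addition itself is reversible), so the new C2 centre is cis to the retained C3 oxygen and excess acid protonates the alkoxide before a 1,2-acyl shift; the closest known reactions are thiol and alkoxide conjugate additions to 7-oxanorbornadiene esters and the base-induced β-elimination opening of 7-oxanorbornene esters to cyclohexadienols.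

Step 3
Reactants: 5 (1S,6R)-2-formyl-6-hydroxycyclohexa-2,4-dien-1-yl benzoate
Product: 6 (1S,6R)-2-formyl-6-(triethylsilyloxy)cyclohexa-2,4-dien-1-yl benzoate
Conditions: TESOTf, 2,6-lutidine, CH2Cl2, −78 °C
Reagents that add atoms: triethylsilyl trifluoromethanesulfonate, CC[Si](CC)(CC)OS(=O)(=O)C(F)(F)F
Why: Silyl ether formation with a silyl triflate and a hindered pyridine base is fast at −78 °C and should cap the C3 hydroxyl before any 1,2-benzoyl shift, without touching a stereocentre.

Step 4
Reactants: 6 (1S,6R)-2-formyl-6-(triethylsilyloxy)cyclohexa-2,4-dien-1-yl benzoate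
Product: 7 (1S,6R)-2-(hydroxymethyl)-6-(triethylsilyloxy)cyclohexa-2,4-dien-1-yl benzoate
Conditions: NaBH4, CeCl3·7H2O, MeOH/CH2Cl2, −78 °C
Reagents that add atoms: none
Why: Luche reduction should reduce the dienal carbonyl in the 1,2 sense only and leave the benzoate and the silyl ether intact.

Step 5
Reactants: 7 (1S,6R)-2-(hydroxymethyl)-6-(triethylsilyloxy)cyclohexa-2,4-dien-1-yl benzoate
Product: 8 (1S,2R,3R,6S)-1-(hydroxymethyl)-3-(triethylsilyloxy)-7-oxabicyclo[4.1.0]hept-4-en-2-yl benzoate
Conditions: Ti(OiPr)4 (10 mol%), L-(+)-diethyl tartrate (12 mol%), t-BuOOH (decane), 4 Å molecular sieves, CH2Cl2, −20 °C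
Reagents that add atoms: tert-butyl hydroperoxide, CC(C)(C)OO
Why: Sharpless asymmetric epoxidation should act only on the C1=C6 bond, the one carrying the free allylic hydroxymethyl group, and L-(+)-diethyl tartrate should direct the oxygen to the face syn to the C2 benzoate (reagent control), which sets C1 and C6.

Step 6
Reactants: 8 (1S,2R,3R,6S)-1-(hydroxymethyl)-3-(triethylsilyloxy)-7-oxabicyclo[4.1.0]hept-4-en-2-yl benzoate
Product: 9 [(1S,2R,3R,6S)-2-(benzoyloxy)-3-(triethylsilyloxy)-7-oxabicyclo[4.1.0]hept-4-en-1-yl]methyl benzoate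
Conditions: BzCl, Et3N, DMAP (cat.), CH2Cl2, 0 °C
Reagents that add atoms: benzoyl chloride, O=C(Cl)c1ccccc1
Why: Acylation of the primary alcohol with benzoyl chloride under nucleophilic catalysis is routine, and the amine base is too weak to start a Payne rearrangement of the epoxy alcohol.

Step 7
Reactants: 9 [(1S,2R,3R,6S)-2-(benzoyloxy)-3-(triethylsilyloxy)-7-oxabicyclo[4.1.0]hept-4-en-1-yl]methyl benzoate
Product: 10 [(1S,2R,3R,6S)-2-(benzoyloxy)-3-hydroxy-7-oxabicyclo[4.1.0]hept-4-en-1-yl]methyl benzoate
Conditions: TBAF, AcOH (1:1), THF, 0 °C to rt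
Reagents that add atoms: none
Why: Fluoride cleavage of the triethylsilyl ether buffered with acetic acid should free the C3 hydroxyl near neutral pH, avoiding both benzoyl shift from C2 and opening of the allylic epoxide.

**Compound list** (bicyclic epoxides 8–10 are numbered as in the target)

1 | furan | c1ccoc1 | starting material
2 | 2-bromoprop-2-enal (2-bromoacrolein) | C=C(Br)C=O | starting material
3 | (1S,2S,4S)-2-bromo-7-oxabicyclo[2.2.1]hept-5-ene-2-carbaldehyde (formyl exo, syn to the oxygen bridge; bromine endo) | O=C[C@]1(Br)C[C@H]2C=C[C@@H]1O2 | intermediate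
4 | (1S,4R)-7-oxabicyclo[2.2.1]hepta-2,5-diene-2-carbaldehyde | O=CC1=C[C@H]2C=C[C@@H]1O2 | intermediate
5 | (1S,6R)-2-formyl-6-hydroxycyclohexa-2,4-dien-1-yl benzoate (hydroxyl and benzoate cis) | O=CC1=CC=C[C@@H](O)[C@H]1OC(=O)c1ccccc1 | intermediate
6 | (1S,6R)-2-formyl-6-(triethylsilyloxy)cyclohexa-2,4-dien-1-yl benzoate | O=CC1=CC=C[C@@H](O[Si](CC)(CC)CC)[C@H]1OC(=O)c1ccccc1 | intermediate
7 | (1S,6R)-2-(hydroxymethyl)-6-(triethylsilyloxy)cyclohexa-2,4-dien-1-yl benzoate | OCC1=CC=C[C@@H](O[Si](CC)(CC)CC)[C@H]1OC(=O)c1ccccc1 | intermediate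
8 | (1S,2R,3R,6S)-1-(hydroxymethyl)-3-(triethylsilyloxy)-7-oxabicyclo[4.1.0]hept-4-en-2-yl benzoate (epoxide, benzoate and silyloxy group all cis) | OC[C@]12O[C@H]1C=C[C@@H](O[Si](CC)(CC)CC)[C@H]2OC(=O)c1ccccc1 | intermediate
9 | [(1S,2R,3R,6S)-2-(benzoyloxy)-3-(triethylsilyloxy)-7-oxabicyclo[4.1.0]hept-4-en-1-yl]methyl benzoate | O=C(OC[C@]12O[C@H]1C=C[C@@H](O[Si](CC)(CC)CC)[C@H]2OC(=O)c1ccccc1)c1ccccc1 | intermediate
10 | [(1S,2R,3R,6S)-2-(benzoyloxy)-3-hydroxy-7-oxabicyclo[4.1.0]hept-4-en-1-yl]methyl benzoate | O=C(OC[C@]12O[C@H]1C=C[C@@H](O)[C@H]2OC(=O)c1ccccc1)c1ccccc1 | target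

**Total step count:** 7. **Longest linear sequence:** 7 steps (1 + 2 → 10).

**Steps most likely to fail**

Step 2 (proposed new method). The weakly nucleophilic carboxylate may add too slowly, so that the strained dienal is consumed by amidine addition or isomerises to a phenol. The ring-opened product may also lose benzoic acid with aromatisation, or undergo a 1,2-benzoyl shift. The fallback sets out from 3 and comes back at 9. Compound 3 is dehydrobrominated with DBU as before and 4 is isolated cold. 4-Methoxybenzyl alcohol with KOtBu (10 mol%) in THF at −40 °C adds as the alkoxide from the bridge face and the enolate opens the bridge, giving the ether (5R,6S)-5-hydroxy-6-[(4-methoxyphenyl)methoxy]cyclohexa-1,3-diene-1-carbaldehyde F1, which can neither migrate nor leave. TESOTf and 2,6-lutidine give its triethylsilyl ether F2. NaBH4 with CeCl3 gives the dienyl carbinol F3. Sharpless epoxidation with L-(+)-diethyl tartrate gives the epoxy alcohol F4. BzCl and Et3N give the primary benzoate F5. DDQ in CH2Cl2 with pH 7 buffer removes the 4-methoxybenzyl group to give the C2 alcohol F6, and BzCl, pyridine and DMAP then give 9.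

Step 5. Reagent control may be incomplete if the C2 benzoate shields the face that the tartrate selects, and the titanium alkoxide may open the vinyl epoxide or take the benzoyl group. The fallback sets out from 7 and comes back at 9, and uses hydroxyl direction from C2 instead of the chiral reagent. K2CO3 in MeOH at 0 °C removes the benzoate to give the diol (1S,6R)-2-(hydroxymethyl)-6-(triethylsilyloxy)cyclohexa-2,4-dien-1-ol F7. VO(acac)2 with t-BuOOH epoxidises C1=C6 syn to the ring hydroxyl to give the epoxy diol F8. BzCl (2.5 equiv), pyridine and DMAP benzoylate both hydroxyls to give 9.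

Step 7. On desilylation the freed C3 hydroxyl may take the benzoyl group from C2, or fluoride may open the allylic epoxide. The fallback sets out from 5 and comes back at 10, and does without a protecting group on C3. Luche reduction of 5 gives the diol (1S,6R)-6-hydroxy-2-(hydroxymethyl)cyclohexa-2,4-dien-1-yl benzoate F9. Sharpless epoxidation with L-(+)-diethyl tartrate, to which the ring secondary allylic alcohol responds far more slowly, gives the epoxy diol F10. BzCl with 2,4,6-collidine at −40 °C then benzoylates the primary hydroxyl only, giving 10.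

**Further compounds**

F1 | step 2 | (5R,6S)-5-hydroxy-6-[(4-methoxyphenyl)methoxy]cyclohexa-1,3-diene-1-carbaldehyde | O=CC1=CC=C[C@@H](O)[C@H]1OCc1ccc(OC)cc1
F2 | step 2 | (5R,6S)-6-[(4-methoxyphenyl)methoxy]-5-(triethylsilyloxy)cyclohexa-1,3-diene-1-carbaldehyde | O=CC1=CC=C[C@@H](O[Si](CC)(CC)CC)[C@H]1OCc1ccc(OC)cc1
F3 | step 2 | [(5R,6S)-6-[(4-methoxyphenyl)methoxy]-5-(triethylsilyloxy)cyclohexa-1,3-dien-1-yl]methanol | OCC1=CC=C[C@@H](O[Si](CC)(CC)CC)[C@H]1OCc1ccc(OC)cc1
F4 | step 2 | [(1S,2R,3R,6S)-2-[(4-methoxyphenyl)methoxy]-3-(triethylsilyloxy)-7-oxabicyclo[4.1.0]hept-4-en-1-yl]methanol | OC[C@]12O[C@H]1C=C[C@@H](O[Si](CC)(CC)CC)[C@H]2OCc1ccc(OC)cc1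
F5 | step 2 | [(1S,2R,3R,6S)-2-[(4-methoxyphenyl)methoxy]-3-(triethylsilyloxy)-7-oxabicyclo[4.1.0]hept-4-en-1-yl]methyl benzoate | O=C(OC[C@]12O[C@H]1C=C[C@@H](O[Si](CC)(CC)CC)[C@H]2OCc1ccc(OC)cc1)c1ccccc1
F6 | step 2 | [(1R,2R,3R,6S)-2-hydroxy-3-(triethylsilyloxy)-7-oxabicyclo[4.1.0]hept-4-en-1-yl]methyl benzoate | O=C(OC[C@]12O[C@H]1C=C[C@@H](O[Si](CC)(CC)CC)[C@H]2O)c1ccccc1
F7 | step 5 | (1S,6R)-2-(hydroxymethyl)-6-(triethylsilyloxy)cyclohexa-2,4-dien-1-ol | OCC1=CC=C[C@@H](O[Si](CC)(CC)CC)[C@H]1O
F8 | step 5 | (1R,2R,3R,6S)-1-(hydroxymethyl)-3-(triethylsilyloxy)-7-oxabicyclo[4.1.0]hept-4-en-2-ol | OC[C@]12O[C@H]1C=C[C@@H](O[Si](CC)(CC)CC)[C@H]2O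
F9 | step 7 | (1S,6R)-6-hydroxy-2-(hydroxymethyl)cyclohexa-2,4-dien-1-yl benzoate | OCC1=CC=C[C@@H](O)[C@H]1OC(=O)c1ccccc1
F10 | step 7 | (1S,2R,3R,6S)-3-hydroxy-1-(hydroxymethyl)-7-oxabicyclo[4.1.0]hept-4-en-2-yl benzoate | OC[C@]12O[C@H]1C=C[C@@H](O)[C@H]2OC(=O)c1ccccc1
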